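Cuts, in retrosynthetic order: O7–Si; the C2'–CH2 bond of the prenyl group (retro-Claisen to the O3' 1,1-dimethylallyl ether), then O3'–CMe2; O1–C2 and C2–C3 of ring C together; O4'–CMe2 and C5'–CH= of ring D.
Enabling feature: C2 of ring C is bonded only to O1, C3, C1' of ring B and H. It can therefore enter as the formyl carbon of a ring B/D aldehyde, placed between the phenolic O1 and the vinyl terminus C3 of a ring A 2-vinylphenol. C4 lies para to O7 and can hold the charge until hydride arrives.
Forward order: rings A and B are bought. Ring D closes first (propargyl Claisen cascade) and ring C second ([5+1] reductive oxa-Prins annulation). The prenyl group reaches C2' last by an O3'-to-C2' Claisen shift, then O7 is freed.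
Stereochemistry: the only stereocentre, C2 (R), is set during ring C closure by the chiral counter-anion of a confined acid. All later steps are basic, neutral or thermal and leave the C2–O1 bond alone.

Key step: step 6

Locants: flavan numbering is used (O1, C2–C4, C4a–C8a for rings C and A; primed numbers for ring B). Ring D is the dimethylpyran fused at C4'–C5'.
Assumption: the sense of induction of the confined acid on this new substrate pair cannot be derived from analogy. The route is written with the (S,S)-acid as the one leading to (2R); should an analytical run show the opposite sense, the (R,R)-acid from (R)-BINOL is used. The acid is prepared separately and is not counted as a step.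

Step 1
Reactants: 1 3,4-dihydroxybenzaldehyde; 2 3-chloro-3-methylbut-1-yne
Product: 3 3-hydroxy-4-[(2-methylbut-3-yn-2-yl)oxy]benzaldehyde
Conditions: K2CO3 (1.05 equiv), KI (0.1 equiv), CuI (2 mol%), DMF, 60 °C, N2
Reagents that add atoms: none
Why: Williamson-type O-propargylation assisted by CuI: the 4-OH, para to the formyl group, is the more acidic hydroxyl, so one equivalent of carbonate should form its phenoxide almost exclusively and this takes up the tertiary propargyl unit, in line with the usual 4-O-selective alkylations of this catechol aldehyde.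

Step 2
Reactants: 3 3-hydroxy-4-[(2-methylbut-3-yn-2-yl)oxy]benzaldehyde
Product: 5 8-hydroxy-2,2-dimethyl-2H-chromene-6-carbaldehyde, via allenyl catechol 4 (not isolated)
Conditions: PhNEt2, 190 °C
Reagents that add atoms: none
Why: Aromatic propargyl Claisen rearrangement to C5, the only free position ortho to O4, gives 4 after enolisation, a 1,5-hydrogen shift and oxa-6π electrocyclisation then close ring D, and the 3-OH stays free here so that no acyl group can migrate to O4 while that oxygen is unmasked.

Step 3
Reactants: 5 8-hydroxy-2,2-dimethyl-2H-chromene-6-carbaldehyde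
Product: 6 6-formyl-2,2-dimethyl-2H-chromen-8-yl acetate
Conditions: Ac2O, pyridine, DMAP (cat.), CH2Cl2, 0 °C to rt
Reagents that add atoms: acetic anhydride, CC(=O)OC(C)=O
Why: Routine DMAP-catalysed O-acetylation of the only hydroxyl; the acetate stops O3' from acting as a nucleophile or catalyst ligand in step 6, raises the electrophilicity of the aldehyde and can later be removed beside the silyl ether.

Step 4
Reactants: 7 2,4-dihydroxybenzaldehyde
Product: 8 2-hydroxy-4-(triisopropylsilyloxy)benzaldehyde
Conditions: TIPSCl (1.05 equiv), imidazole, CH2Cl2, 0 °C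
Reagents that add atoms: chlorotriisopropylsilane, CC(C)[Si](Cl)(C(C)C)C(C)C
Why: Imidazole-promoted silyl ether formation: the 2-OH is hydrogen-bonded to the formyl oxygen and shielded by it, so one equivalent of the bulky chloride should take the 4-OH only.

Step 5
Reactants: 8 2-hydroxy-4-(triisopropylsilyloxy)benzaldehyde
Product: 9 2-vinyl-5-(triisopropylsilyloxy)phenol
Conditions: MePPh3Br (2.6 equiv), KOtBu (2.5 equiv), THF, 0 °C to rt; aq. NH4Cl
Reagents that add atoms: methyltriphenylphosphonium bromide, C[P+](c1ccccc1)(c1ccccc1)c1ccccc1.[Br-]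
Why: Wittig methylenation as routinely run on salicylaldehydes: the first equivalent of ylide only deprotonates the phenol, the phenoxide aldehyde still reacts with the excess, and the slight excess of phosphonium salt leaves no free alkoxide to attack the aryl silyl ether.

Step 6
Reactants: 6 6-formyl-2,2-dimethyl-2H-chromen-8-yl acetate; 9 2-vinyl-5-(triisopropylsilyloxy)phenol
Product: 12 6-[(2R)-7-(triisopropylsilyloxy)chroman-2-yl]-2,2-dimethyl-2H-chromen-8-yl acetate, via aryloxycarbenium ion 10 (not isolated), via C4 benzylic cation 11 (not isolated)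
Conditions: (S,S)-imino-imidodiphosphoric acid [two (S)-3,3'-bis(2,4,6-triethylphenyl)-BINOL units on a P(=O)–NH–P(=NSO2CF3) core] (5 mol%), diethyl 2,6-dimethyl-1,4-dihydropyridine-3,5-dicarboxylate (1.2 equiv), 5 Å MS, PhMe, −20 °C, 6 (1.1 equiv), slow addition of 9
Reagents that add atoms: none
Why: Proposed new method: the acid condenses the phenolic OH of 9 with the formyl carbon of 6, the water going to the sieves, to give the aryloxycarbenium ion 10, whose charge is shared with the para oxygen O4' of ring D; the vinyl terminus C3 then attacks C2, and the C4 cation 11, stabilised by O7 (para) and O1 (ortho), takes a hydride from the dihydropyridine, so that O1–C2 and C2–C3 form in one flask and C4 is left as a plain CH2. The closest known reaction types are the asymmetric Prins cyclisation of homoallylic alcohols with aromatic aldehydes under confined imidodiphosphate-type acids and the chiral-acid, Hantzsch-ester reduction of ortho-quinone methides and benzylic cations; a phenol as the hydroxyl partner and a reductive end to the Prins cascade are the untested elements, and the imino-imidodiphosphate acidity is chosen because acids of comparable strength are already used together with Hantzsch esters. Ring C closes in the 6-endo-trig mode at the styrene, the only mode that places the charge on the benzylic carbon C4 (5-exo closure would need a primary cation). C2 is the only new stereocentre and its (R) configuration is decided by which face of the planar C2 cation the confined chiral anion leaves open to C3; the reverse order of events (C–C bond, hydride, then C–O bond) would pass through a C2 benzylic cation held by the same anion, and the oxonia-Cope scrambling that erodes selectivity in ordinary Prins reactions is shut off because the C4a–C8a bond belongs to the arene ring A. The step needs ring closure to outrun hydride delivery to C2, direct reduction of the aldehyde, and protonation or oligomerisation of the styrene: intramolecularity and the para-silyloxy activation of the vinyl group favour closure, the dihydropyridine is barely soluble in cold toluene and so stays at a low stationary concentration, and 9 is fed slowly into an excess of 6. Only the vinyl group can reach C2, since ring B carries no prenyl group yet and the ring D alkene is remote and deactivated by the formyl and acetoxy groups; the acetate also tempers re-ionisation of the product at C2, and the two bulky ends (TIPS, ring D) sit para to the reacting atoms and can point out of the catalyst cleft.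

Step 7
Reactants: 12 6-[(2R)-7-(triisopropylsilyloxy)chroman-2-yl]-2,2-dimethyl-2H-chromen-8-yl acetate
Product: 13 6-[(2R)-7-(triisopropylsilyloxy)chroman-2-yl]-2,2-dimethyl-2H-chromen-8-ol
Conditions: K2CO3 (0.2 equiv), MeOH/THF, 0 °C
Reagents that add atoms: none
Why: Zemplén-type transesterification of an aryl acetate is much faster than methoxide attack on the hindered aryl TIPS ether, and C2 has no handle for epimerisation under base because O4' is alkylated.

Step 8
Reactants: 14 2-methylbut-3-en-2-ol
Product: 15 tert-butyl 2-methylbut-3-en-2-yl carbonate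
Conditions: n-BuLi, THF, 0 °C; Boc2O, 0 °C to rt; aq. work-up
Reagents that add atoms: di-tert-butyl dicarbonate, CC(C)(C)OC(=O)OC(=O)OC(C)(C)C
Why: Acylation of the lithium alkoxide with Boc2O is the standard preparation of tertiary allylic tert-butyl carbonates.

Step 9
Reactants: 13 6-[(2R)-7-(triisopropylsilyloxy)chroman-2-yl]-2,2-dimethyl-2H-chromen-8-ol; 15 tert-butyl 2-methylbut-3-en-2-yl carbonate
Product: 16 (2R)-2-{2,2-dimethyl-8-[(2-methylbut-3-en-2-yl)oxy]-2H-chromen-6-yl}-7-(triisopropylsilyloxy)chroman
Conditions: Pd(PPh3)4 (5 mol%), THF, 0 °C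
Reagents that add atoms: none
Why: Tsuji–Trost O-allylation: zerovalent palladium ionises 15 with loss of CO2 and tert-butoxide, the latter deprotonates 13, and under kinetic control in the cold the phenoxide attacks the more substituted, more cationic terminus of the 1,1-dimethyl-π-allyl complex to give the branched ether.

Step 10
Reactants: 16 (2R)-2-{2,2-dimethyl-8-[(2-methylbut-3-en-2-yl)oxy]-2H-chromen-6-yl}-7-(triisopropylsilyloxy)chroman
Product: 18 6-[(2R)-7-(triisopropylsilyloxy)chroman-2-yl]-2,2-dimethyl-7-(3-methylbut-2-enyl)-2H-chromen-8-ol, via ortho-dienone 17 (not isolated)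
Conditions: o-xylene, 130 °C, base-washed glassware
Reagents that add atoms: none
Why: Aromatic Claisen rearrangement: of the two positions ortho to O3', C4' is blocked by the ring D oxygen, so the allyl terminus bonds to C2', the allyl inversion turns the 1,1-dimethylallyl unit into the prenyl group, 17 enolises, and the gem-dimethyl substitution lets the shift run at a moderate temperature that leaves C2 untouched.

Step 11
Reactants: 18 6-[(2R)-7-(triisopropylsilyloxy)chroman-2-yl]-2,2-dimethyl-7-(3-methylbut-2-enyl)-2H-chromen-8-ol
Product: 19 (2R)-2-[8-hydroxy-2,2-dimethyl-7-(3-methylbut-2-enyl)-2H-chromen-6-yl]chroman-7-ol (target)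
Conditions: TBAF (1.1 equiv), AcOH (1.1 equiv), THF, 0 °C
Reagents that add atoms: none
Why: Fluoride cleavage of the aryl silyl ether, buffered with acetic acid so that the medium is neither basic enough to expose the electron-rich phenoxides to oxidation nor acidic enough to cyclise the ortho-prenylphenol or ionise C2–O1.

Compound list
1 | 3,4-dihydroxybenzaldehyde | O=Cc1ccc(O)c(O)c1 | starting material
2 | 3-chloro-3-methylbut-1-yne | C#CC(C)(C)Cl | starting material
3 | 3-hydroxy-4-[(2-methylbut-3-yn-2-yl)oxy]benzaldehyde | C#CC(C)(C)Oc1ccc(C=O)cc1O | intermediate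
4 | 3,4-dihydroxy-5-(3-methylbuta-1,2-dienyl)benzaldehyde (not isolated) | CC(C)=C=Cc1cc(C=O)cc(O)c1O | intermediate
5 | 8-hydroxy-2,2-dimethyl-2H-chromene-6-carbaldehyde | CC1(C)C=Cc2cc(C=O)cc(O)c2O1 | intermediate
6 | 6-formyl-2,2-dimethyl-2H-chromen-8-yl acetate | CC(=O)Oc1cc(C=O)cc2c1OC(C)(C)C=C2 | intermediate
7 | 2,4-dihydroxybenzaldehyde | O=Cc1ccc(O)cc1O | starting material
8 | 2-hydroxy-4-(triisopropylsilyloxy)benzaldehyde | O=Cc1ccc(O[Si](C(C)C)(C(C)C)C(C)C)cc1O | intermediate
9 | 2-vinyl-5-(triisopropylsilyloxy)phenol | C=Cc1ccc(O[Si](C(C)C)(C(C)C)C(C)C)cc1O | intermediate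
10 | [(8-acetoxy-2,2-dimethyl-2H-chromen-6-yl)methylidene][2-vinyl-5-(triisopropylsilyloxy)phenyl]oxonium, paired with the catalyst anion (not isolated) | C=Cc1ccc(O[Si](C(C)C)(C(C)C)C(C)C)cc1[O+]=Cc1cc(OC(C)=O)c2OC(C)(C)C=Cc2c1 | intermediate
11 | (2R)-2-(8-acetoxy-2,2-dimethyl-2H-chromen-6-yl)-7-(triisopropylsilyloxy)chroman-4-ylium, paired with the catalyst anion (not isolated) | CC(=O)Oc1cc([C@H]2C[CH+]c3ccc(O[Si](C(C)C)(C(C)C)C(C)C)cc3O2)cc2c1OC(C)(C)C=C2 | intermediate
12 | 6-[(2R)-7-(triisopropylsilyloxy)chroman-2-yl]-2,2-dimethyl-2H-chromen-8-yl acetate | CC(=O)Oc1cc([C@H]2CCc3ccc(O[Si](C(C)C)(C(C)C)C(C)C)cc3O2)cc2c1OC(C)(C)C=C2 | intermediate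
13 | 6-[(2R)-7-(triisopropylsilyloxy)chroman-2-yl]-2,2-dimethyl-2H-chromen-8-ol | Oc1cc([C@H]2CCc3ccc(O[Si](C(C)C)(C(C)C)C(C)C)cc3O2)cc2c1OC(C)(C)C=C2 | intermediate
14 | 2-methylbut-3-en-2-ol | C=CC(C)(C)O | starting material
15 | tert-butyl 2-methylbut-3-en-2-yl carbonate | C=CC(C)(C)OC(=O)OC(C)(C)C | intermediate
16 | (2R)-2-{2,2-dimethyl-8-[(2-methylbut-3-en-2-yl)oxy]-2H-chromen-6-yl}-7-(triisopropylsilyloxy)chroman | C=CC(C)(C)Oc1cc([C@H]2CCc3ccc(O[Si](C(C)C)(C(C)C)C(C)C)cc3O2)cc2c1OC(C)(C)C=C2 | intermediate
17 | 6-[(2R)-7-(triisopropylsilyloxy)chroman-2-yl]-2,2-dimethyl-7-(3-methylbut-2-enyl)-2H-chromen-8(7H)-one, C7 of the dienone unassigned (not isolated) | CC(C)=CCC1C(=O)C2=C(C=CC(C)(C)O2)C=C1[C@H]1CCc2ccc(O[Si](C(C)C)(C(C)C)C(C)C)cc2O1 | intermediate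
18 | 6-[(2R)-7-(triisopropylsilyloxy)chroman-2-yl]-2,2-dimethyl-7-(3-methylbut-2-enyl)-2H-chromen-8-ol | CC(C)=CCc1c([C@H]2CCc3ccc(O[Si](C(C)C)(C(C)C)C(C)C)cc3O2)cc2c(c1O)OC(C)(C)C=C2 | intermediate
19 | (2R)-2-[8-hydroxy-2,2-dimethyl-7-(3-methylbut-2-enyl)-2H-chromen-6-yl]chroman-7-ol | CC(C)=CCc1c([C@H]2CCc3ccc(O)cc3O2)cc2c(c1O)OC(C)(C)C=C2 | target

Total step count: 11. Longest linear sequence: 8 steps (1, 2, 3, 6, 7, 9, 10, 11) from 3,4-dihydroxybenzaldehyde.

Steps most likely to fail

Step 6.
- What may go wrong: hydride transfer to the C2 cation before the ring closes (reductive etherification); acid-induced reduction or oligomerisation of the vinylphenol; weak facial selectivity if the large partners do not sit in the catalyst cleft; slow loss of enantiopurity by reversible C2–O1 ionisation.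
- Fallback: the two bonds are made in separate, known operations. The path sets out from 9 and 6 and returns at 13, so step 7 is no longer needed.
- Phenol 9 is acetylated (Ac2O, pyridine) to 2-vinyl-5-(triisopropylsilyloxy)phenyl acetate F1.
- Anti-Markovnikov hydroboration with Et2BH gives {2-[2-acetoxy-4-(triisopropylsilyloxy)phenyl]ethyl}diethylborane F2.
- Boron–zinc exchange with neat Et2Zn at 0 °C, followed by removal of the volatiles, gives bis{2-[2-acetoxy-4-(triisopropylsilyloxy)phenyl]ethyl}zinc F3.
- This reagent is added to aldehyde 6 with Ti(OiPr)4 and (1R,2R)-1,2-bis(trifluoromethanesulfonamido)cyclohexane (8 mol%) in toluene at −20 °C. By analogy with simple aromatic aldehydes this catalytic asymmetric dialkylzinc addition should give 6-{(1S)-3-[2-acetoxy-4-(triisopropylsilyloxy)phenyl]-1-hydroxypropyl}-2,2-dimethyl-2H-chromen-8-yl acetate F4.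
- Partial loss or migration of an acetate here is harmless, because K2CO3 in MeOH then removes both to give 6-{(1S)-1-hydroxy-3-[2-hydroxy-4-(triisopropylsilyloxy)phenyl]propyl}-2,2-dimethyl-2H-chromen-8-ol F5.
- Intramolecular Mitsunobu etherification (PPh3, DIAD, dilute toluene, 0 °C) closes ring C with inversion at C2 and delivers 13.

Step 10.
- What may go wrong: loss of the tertiary allyl group by ionisation or retro-ene cleavage instead of rearrangement; a sluggish shift into the crowded C2' position; acid-trace cyclisation of the ortho-prenylphenol on long heating.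
- Fallback: the sigmatropic shift is replaced by intermolecular C-alkylation. The path sets out from 13 and returns at 18, bypassing steps 8 to 10.
- The sodium phenoxide of 13 (NaH, toluene) is treated with prenyl bromide in the non-polar medium. Tight ion pairing there steers alkylation to the ortho carbon, and C2' is the only free ortho position. Any O-prenyl ether is separated.
- No compound outside the list arises on this path (F0).

Step 9.
- What may go wrong: attack at the unsubstituted allyl terminus, or palladium-mediated re-ionisation of the branched ether and drift to the linear prenyl ether. The linear ether would carry the wrong allyl connectivity into the Claisen step.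
- Fallback: the π-allyl chemistry is replaced by propargylation and semi-hydrogenation. The path sets out from 13 and 2 and returns at 16.
- Phenol 13 is alkylated with 2 (DBU, CuCl2 1 mol%, MeCN, 0 °C) to (2R)-2-{2,2-dimethyl-8-[(2-methylbut-3-yn-2-yl)oxy]-2H-chromen-6-yl}-7-(triisopropylsilyloxy)chroman F6.
- The terminal alkyne is then semi-hydrogenated (H2, Pd/CaCO3 poisoned with Pb(OAc)2, quinoline, EtOAc, rt) to 16. The hindered ring D alkene should stay untouched.

Further compounds
F1 | step 6 | 2-vinyl-5-(triisopropylsilyloxy)phenyl acetate | C=Cc1ccc(O[Si](C(C)C)(C(C)C)C(C)C)cc1OC(C)=O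
F2 | step 6 | {2-[2-acetoxy-4-(triisopropylsilyloxy)phenyl]ethyl}diethylborane | CCB(CC)CCc1ccc(O[Si](C(C)C)(C(C)C)C(C)C)cc1OC(C)=O
F3 | step 6 | bis{2-[2-acetoxy-4-(triisopropylsilyloxy)phenyl]ethyl}zinc | CC(=O)Oc1cc(O[Si](C(C)C)(C(C)C)C(C)C)ccc1CC[Zn]CCc1ccc(O[Si](C(C)C)(C(C)C)C(C)C)cc1OC(C)=O
F4 | step 6 | 6-{(1S)-3-[2-acetoxy-4-(triisopropylsilyloxy)phenyl]-1-hydroxypropyl}-2,2-dimethyl-2H-chromen-8-yl acetate | CC(=O)Oc1cc([C@@H](O)CCc3ccc(O[Si](C(C)C)(C(C)C)C(C)C)cc3OC(C)=O)cc2c1OC(C)(C)C=C2
F5 | step 6 | 6-{(1S)-1-hydroxy-3-[2-hydroxy-4-(triisopropylsilyloxy)phenyl]propyl}-2,2-dimethyl-2H-chromen-8-ol | Oc1cc([C@@H](O)CCc3ccc(O[Si](C(C)C)(C(C)C)C(C)C)cc3O)cc2c1OC(C)(C)C=C2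
F6 | step 9 | (2R)-2-{2,2-dimethyl-8-[(2-methylbut-3-yn-2-yl)oxy]-2H-chromen-6-yl}-7-(triisopropylsilyloxy)chroman | C#CC(C)(C)Oc1cc([C@H]2CCc3ccc(O[Si](C(C)C)(C(C)C)C(C)C)cc3O2)cc2c1OC(C)(C)C=C2
F0 | step 10 | none | none
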